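**Assumption:** locants C1–C10 in the text are those of the target's carotane (daucane) skeleton: C1 = methyl-bearing ring-fusion carbon, C4 = carbinol carbon, C5 = ring-fusion CH, C6 = aroyloxy carbon, C8 = methyl-bearing olefinic carbon, C10 = isovaleryloxy carbon. 3-Methylbut-3-enal is taken as not purchasable and is made in step 2. The route is a design proposal; nothing here has been run.

## Retrosynthetic overview

1. Target 23 ← phenol unmasking ← three-component ring opening of the oxa-bridged ether 19, which forms the C10–O ester bond with inversion and acylates the bridging oxygen at C6 in the same operation.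
2. 19 ← ring-closing metathesis of the cis-2-vinyl-5-methallyl tetrahydrofuran 18 (seven-membered carbocycle formed last).
3. The C4 carbinol of 18 ← convex-face epoxidation and hydride opening of cyclopentene 16 ← ketone 13.
4. The tetrahydrofuran of 13 (C6–O–C10) ← SN2′ C–O cyclisation of the Z-allylic alcohol 12.
5. The C1/C5/C6 triad ← Cu-catalysed conjugate methylation / aldol of enynone 5, made from 3-ethoxycyclopentenone. Ring order: cyclopentane (purchased), then tetrahydrofuran, then cycloheptene, then ether bridge cleaved.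

## Route

Step 1
Reactants: 1 3-ethoxycyclopent-2-en-1-one; 2 tert-butyldimethyl(prop-2-yn-1-yloxy)silane
Product: 5 3-{3-[(tert-butyldimethylsilyl)oxy]prop-1-yn-1-yl}cyclopent-2-en-1-one, via lithium acetylide 3 (not isolated), via tertiary lithium alkoxide 4 (not isolated)
Conditions: n-BuLi, THF, −78 °C; add 1, −78 → 0 °C; 1 M HCl, 0 °C
Reagents that add atoms: none
Why: Stork–Danheiser sequence: 1,2-addition of the acetylide to the vinylogous ester, then acid hydrolysis/elimination, transposes the enone and puts the alkynyl group on the β-carbon.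

Step 2
Reactants: 6 3-methylbut-3-en-1-ol
Product: 7 3-methylbut-3-enal
Conditions: PhI(OAc)2, TEMPO (10 mol %), CH2Cl2, 0 °C → rt; solution used directly
Reagents that add atoms: none
Why: Oxoammonium (TEMPO) oxidation under non-basic conditions gives the β,γ-unsaturated aldehyde without isomerisation to the conjugated enal.

Step 3
Reactants: 5 3-{3-[(tert-butyldimethylsilyl)oxy]prop-1-yn-1-yl}cyclopent-2-en-1-one; 7 3-methylbut-3-enal
Product: 10 (2S,3R)-2-[(1R)-1-hydroxy-3-methylbut-3-en-1-yl]-3-methyl-3-{3-[(tert-butyldimethylsilyl)oxy]prop-1-yn-1-yl}cyclopentan-1-one, via bromomagnesium enolate 8 (not isolated), via triisopropoxytitanium enolate 9 (not isolated)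
Conditions: MeMgBr, Cu(OTf)2 (5 mol %), chiral hydroxyalkyl imidazolinium salt (NHC precursor, 7.5 mol %), Et2O, −30 °C; ClTi(Oi-Pr)3, −78 °C; then 7, −78 °C
Reagents that add atoms: methylmagnesium bromide, C[Mg]Br
Why: Cu–NHC-catalysed asymmetric 1,4-addition to the cyclic enynone sets C1 (ligand enantiomer chosen for R); the regiodefined enolate, as its titanium enolate, undergoes a syn-selective aldol addition on the face of the slim alkynyl group (anti to methyl), setting C5 and C6.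

Step 4
Reactants: 10 (2S,3R)-2-[(1R)-1-hydroxy-3-methylbut-3-en-1-yl]-3-methyl-3-{3-[(tert-butyldimethylsilyl)oxy]prop-1-yn-1-yl}cyclopentan-1-one
Product: 11 (2S,3S)-2-[(1R)-1-hydroxy-3-methylbut-3-en-1-yl]-3-methyl-3-{(1Z)-3-[(tert-butyldimethylsilyl)oxy]prop-1-en-1-yl}cyclopentan-1-one
Conditions: H2 (1 atm), Pd/CaCO3 poisoned with Pb(OAc)2, quinoline, EtOAc, rt
Reagents that add atoms: none
Why: Lindlar semi-hydrogenation gives the Z-alkene needed for ring closure and leaves the 1,1-disubstituted alkene untouched (the C3 descriptor changes only through CIP priorities).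

Step 5
Reactants: 11 (2S,3S)-2-[(1R)-1-hydroxy-3-methylbut-3-en-1-yl]-3-methyl-3-{(1Z)-3-[(tert-butyldimethylsilyl)oxy]prop-1-en-1-yl}cyclopentan-1-one
Product: 13 (1S,3R,3aS,6aR)-1-ethenyl-6a-methyl-3-(2-methylprop-2-en-1-yl)hexahydro-1H-cyclopenta[c]furan-4-one, via diol 12 (not isolated)
Conditions: HF·pyridine, THF, 0 °C; then crude diol, Ph3PAuCl (5 mol %), AgOTf (5 mol %), 4 Å MS, CH2Cl2, 0 °C → rt
Reagents that add atoms: none
Why: Desilylation, then gold-catalysed dehydrative SN2′ cyclisation of the monoallylic diol (5-exo attack of the C6 hydroxyl on C10), forms the C6–O–C10 tetrahydrofuran; the new vinyl group takes the exo (convex) position of the cis-fused bicycle, cis to the methallyl group.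

Step 6
Reactants: 13 (1S,3R,3aS,6aR)-1-ethenyl-6a-methyl-3-(2-methylprop-2-en-1-yl)hexahydro-1H-cyclopenta[c]furan-4-one
Product: 15 (1S,3R,3aS,6aR)-1-ethenyl-6a-methyl-3-(2-methylprop-2-en-1-yl)-3,3a,6,6a-tetrahydro-1H-cyclopenta[c]furan-4-yl trifluoromethanesulfonate, via potassium enolate 14 (not isolated)
Conditions: KN(SiMe3)2, THF, −78 °C; PhNTf2, −78 → 0 °C; aq. NH4Cl
Reagents that add atoms: N-phenylbis(trifluoromethanesulfonimide), FC(F)(F)S(=O)(=O)N(c1ccccc1)S(=O)(=O)C(F)(F)F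
Why: Kinetic deprotonation at the unhindered C3 methylene (not the C5 methine, which would expel the β-alkoxide) followed by O-triflation gives the enol triflate regiospecifically.

Step 7
Reactants: 15 (1S,3R,3aS,6aR)-1-ethenyl-6a-methyl-3-(2-methylprop-2-en-1-yl)-3,3a,6,6a-tetrahydro-1H-cyclopenta[c]furan-4-yl trifluoromethanesulfonate
Product: 16 (1S,3R,3aS,6aR)-1-ethenyl-6a-methyl-3-(2-methylprop-2-en-1-yl)-4-(propan-2-yl)-3,3a,6,6a-tetrahydro-1H-cyclopenta[c]furan
Conditions: i-PrMgCl, Fe(acac)3 (5 mol %), THF/NMP, −30 °C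
Reagents that add atoms: isopropylmagnesium chloride, CC(C)[Mg]Cl
Why: Iron-catalysed Kumada-type cross-coupling of the alkenyl triflate with the secondary Grignard reagent installs the isopropyl group with the C3=C4 double bond fixed in place.

Step 8
Reactants: 16 (1S,3R,3aS,6aR)-1-ethenyl-6a-methyl-3-(2-methylprop-2-en-1-yl)-4-(propan-2-yl)-3,3a,6,6a-tetrahydro-1H-cyclopenta[c]furan
Product: 17 (1S,3R,3aS,4S,5R,6aR)-4,5-epoxy-1-ethenyl-6a-methyl-3-(2-methylprop-2-en-1-yl)-4-(propan-2-yl)hexahydro-1H-cyclopenta[c]furan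
Conditions: m-CPBA (1.0 equiv), CH2Cl2, −20 °C
Reagents that add atoms: m-chloroperoxybenzoic acid, OOC(=O)c1cccc(Cl)c1
Why: Prilezhaev epoxidation takes the trisubstituted, most electron-rich alkene first and from the convex face of the cis-fused bicycle (the face of the angular methyl and H-5), which sets the C4–O bond β.

Step 9
Reactants: 17 (1S,3R,3aS,4S,5R,6aR)-4,5-epoxy-1-ethenyl-6a-methyl-3-(2-methylprop-2-en-1-yl)-4-(propan-2-yl)hexahydro-1H-cyclopenta[c]furan
Product: 18 (1S,3R,3aS,4S,6aR)-1-ethenyl-6a-methyl-3-(2-methylprop-2-en-1-yl)-4-(propan-2-yl)hexahydro-1H-cyclopenta[c]furan-4-ol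
Conditions: LiEt3BH, THF, 0 °C → rt
Reagents that add atoms: none
Why: SN2 hydride opening of the trisubstituted epoxide at the secondary carbon C3 leaves the C4–O bond intact and gives the tertiary 4β-alcohol.

Step 10
Reactants: 18 (1S,3R,3aS,4S,6aR)-1-ethenyl-6a-methyl-3-(2-methylprop-2-en-1-yl)-4-(propan-2-yl)hexahydro-1H-cyclopenta[c]furan-4-ol
Product: 19 (3S,3aS,4R,8S,8aR)-4,8-epoxy-6,8a-dimethyl-3-(propan-2-yl)-1,2,3,3a,4,5,8,8a-octahydroazulen-3-ol
Conditions: second-generation Hoveyda–Grubbs catalyst (5 mol %), toluene (0.005 M), 80 °C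
Reagents that add atoms: none
Why: Ring-closing metathesis of the cis-disposed vinyl and methallyl groups forms the trisubstituted C8=C9 olefin and the seven-membered carbocycle as an 8-oxabicyclo[3.2.1]oct-2-ene.

Step 11
Reactants: 19 (3S,3aS,4R,8S,8aR)-4,8-epoxy-6,8a-dimethyl-3-(propan-2-yl)-1,2,3,3a,4,5,8,8a-octahydroazulen-3-ol
Product: 22 (3S,3aS,4R,8R,8aR)-3-hydroxy-6,8a-dimethyl-8-[(3-methylbutanoyl)oxy]-3-(propan-2-yl)-1,2,3,3a,4,5,8,8a-octahydroazulen-4-yl 4-(acetyloxy)benzoate, via silyl ether 20 (not isolated), via silylated diester 21 (not isolated)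
Conditions: 3-methylbutanoic acid (1.1 equiv), Me3SiOTf (2.3 equiv), 2,6-lutidine (2.1 equiv), CH2Cl2, −78 °C; 4-acetoxybenzoyl chloride (1.1 equiv), −40 → −10 °C; 1 M HCl, THF, 0 °C
Reagents that add atoms: 3-methylbutanoic acid, CC(C)CC(O)=O; 4-acetoxybenzoyl chloride, CC(=O)Oc1ccc(cc1)C(Cl)=O
Why: Proposed new method: a silyl-triflate-catalysed hetero-diacylative ether opening — Me3SiOTf first silylates the tertiary alcohol and the acid, and the remaining ~20 mol % converts the aroyl chloride into a trace of aroyl triflate that O-acylates the bridging ether oxygen; the acyloxonium can ionise only at allylic C10, and trimethylsilyl isovalerate attacks C10 anti to the departing, still C6-bound aroyloxy group (contact ion pair, helped by transannular shielding of the α face by the aroate carbonyl), giving the 10β-isovalerate with inversion and the 6α-aroate with retention while Me3SiCl is released and Me3SiOTf regenerated; the closest known chemistry is Lewis-acid acylative cleavage of ethers by acyl halides or anhydrides (one acyl type only) and Me3SiOTf-catalysed SN1 substitution of allylic or anomeric ethers by silyl nucleophiles.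

Step 12
Reactants: 22 (3S,3aS,4R,8R,8aR)-3-hydroxy-6,8a-dimethyl-8-[(3-methylbutanoyl)oxy]-3-(propan-2-yl)-1,2,3,3a,4,5,8,8a-octahydroazulen-4-yl 4-(acetyloxy)benzoate
Product: 23 (3S,3aS,4R,8R,8aR)-3-hydroxy-6,8a-dimethyl-8-[(3-methylbutanoyl)oxy]-3-(propan-2-yl)-1,2,3,3a,4,5,8,8a-octahydroazulen-4-yl 4-hydroxybenzoate (CNP0086724.1)
Conditions: K2CO3 (0.2 equiv), MeOH, 0 °C, 20 min
Reagents that add atoms: none
Why: Chemoselective transesterification: the phenyl acetate is methanolysed far faster than the two hindered secondary alkyl esters.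

## Compound list

1 | 3-ethoxycyclopent-2-en-1-one | CCOC1=CC(=O)CC1 | starting material
2 | tert-butyldimethyl(prop-2-yn-1-yloxy)silane | C#CCO[Si](C)(C)C(C)(C)C | starting material
3 | lithium 3-[(tert-butyldimethylsilyl)oxy]prop-1-yn-1-ide | [Li]C#CCO[Si](C)(C)C(C)(C)C | intermediate (not isolated)
4 | lithium 3-ethoxy-1-{3-[(tert-butyldimethylsilyl)oxy]prop-1-yn-1-yl}cyclopent-2-en-1-olate (racemic) | CCOC1=CC([O-])(C#CCO[Si](C)(C)C(C)(C)C)CC1.[Li+] | intermediate (not isolated)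
5 | 3-{3-[(tert-butyldimethylsilyl)oxy]prop-1-yn-1-yl}cyclopent-2-en-1-one | O=C1CCC(C#CCO[Si](C)(C)C(C)(C)C)=C1 | intermediate
6 | 3-methylbut-3-en-1-ol | CC(=C)CCO | starting material
7 | 3-methylbut-3-enal | CC(=C)CC=O | intermediate
8 | bromomagnesium (3R)-3-methyl-3-{3-[(tert-butyldimethylsilyl)oxy]prop-1-yn-1-yl}cyclopent-1-en-1-olate | CC(C)(C)[Si](C)(C)OCC#C[C@]1(C)CCC(O[Mg]Br)=C1 | intermediate (not isolated)
9 | triisopropoxytitanium (3R)-3-methyl-3-{3-[(tert-butyldimethylsilyl)oxy]prop-1-yn-1-yl}cyclopent-1-en-1-olate | CC(C)(C)[Si](C)(C)OCC#C[C@]1(C)CCC(O[Ti](OC(C)C)(OC(C)C)OC(C)C)=C1 | intermediate (not isolated)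
10 | (2S,3R)-2-[(1R)-1-hydroxy-3-methylbut-3-en-1-yl]-3-methyl-3-{3-[(tert-butyldimethylsilyl)oxy]prop-1-yn-1-yl}cyclopentan-1-one (syn aldol; hydroxyalkyl cis to alkynyl) | CC(C)(C)[Si](C)(C)OCC#C[C@]1(C)CCC(=O)[C@@H]1[C@H](O)CC(C)=C | intermediate
11 | (2S,3S)-2-[(1R)-1-hydroxy-3-methylbut-3-en-1-yl]-3-methyl-3-{(1Z)-3-[(tert-butyldimethylsilyl)oxy]prop-1-en-1-yl}cyclopentan-1-one | CC(C)(C)[Si](C)(C)OC/C=C\[C@]1(C)CCC(=O)[C@@H]1[C@H](O)CC(C)=C | intermediate
12 | (2S,3S)-2-[(1R)-1-hydroxy-3-methylbut-3-en-1-yl]-3-[(1Z)-3-hydroxyprop-1-en-1-yl]-3-methylcyclopentan-1-one | OC/C=C\[C@]1(C)CCC(=O)[C@@H]1[C@H](O)CC(C)=C | intermediate (not isolated)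
13 | (1S,3R,3aS,6aR)-1-ethenyl-6a-methyl-3-(2-methylprop-2-en-1-yl)hexahydro-1H-cyclopenta[c]furan-4-one (vinyl and methallyl cis, both exo) | C=C[C@H]2[C@]3(C)CCC(=O)[C@@H]3[C@H](O2)CC(C)=C | intermediate
14 | potassium (1S,3R,3aS,6aR)-1-ethenyl-6a-methyl-3-(2-methylprop-2-en-1-yl)-3,3a,6,6a-tetrahydro-1H-cyclopenta[c]furan-4-olate | C=C[C@H]2[C@]3(C)CC=C([O-])[C@@H]3[C@H](O2)CC(C)=C.[K+] | intermediate (not isolated)
15 | (1S,3R,3aS,6aR)-1-ethenyl-6a-methyl-3-(2-methylprop-2-en-1-yl)-3,3a,6,6a-tetrahydro-1H-cyclopenta[c]furan-4-yl trifluoromethanesulfonate | C=C[C@H]2[C@]3(C)CC=C(OS(=O)(=O)C(F)(F)F)[C@@H]3[C@H](O2)CC(C)=C | intermediate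
16 | (1S,3R,3aS,6aR)-1-ethenyl-6a-methyl-3-(2-methylprop-2-en-1-yl)-4-(propan-2-yl)-3,3a,6,6a-tetrahydro-1H-cyclopenta[c]furan | C=C[C@H]2[C@]3(C)CC=C(C(C)C)[C@@H]3[C@H](O2)CC(C)=C | intermediate
17 | (1S,3R,3aS,4S,5R,6aR)-4,5-epoxy-1-ethenyl-6a-methyl-3-(2-methylprop-2-en-1-yl)-4-(propan-2-yl)hexahydro-1H-cyclopenta[c]furan (epoxide oxygen cis to the angular methyl) | C=C[C@H]2[C@]3(C)C[C@H]4O[C@@]4(C(C)C)[C@@H]3[C@H](O2)CC(C)=C | intermediate
18 | (1S,3R,3aS,4S,6aR)-1-ethenyl-6a-methyl-3-(2-methylprop-2-en-1-yl)-4-(propan-2-yl)hexahydro-1H-cyclopenta[c]furan-4-ol | C=C[C@H]2[C@]3(C)CC[C@](O)(C(C)C)[C@@H]3[C@H](O2)CC(C)=C | intermediate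
19 | (3S,3aS,4R,8S,8aR)-4,8-epoxy-6,8a-dimethyl-3-(propan-2-yl)-1,2,3,3a,4,5,8,8a-octahydroazulen-3-ol (ether bridge C6–O–C10, anti to the angular methyl) | CC1=C[C@H]2[C@]3(C)CC[C@](O)(C(C)C)[C@@H]3[C@H](O2)C1 | intermediate
20 | trimethylsilyl ether of 19 at the tertiary hydroxyl | CC1=C[C@H]2[C@]3(C)CC[C@](O[Si](C)(C)C)(C(C)C)[C@@H]3[C@H](O2)C1 | intermediate (not isolated)
21 | trimethylsilyl ether of 22 at the tertiary hydroxyl | CC1=C[C@@H](OC(=O)CC(C)C)[C@]2(C)CC[C@](O[Si](C)(C)C)(C(C)C)[C@@H]2[C@H](OC(=O)c2ccc(OC(C)=O)cc2)C1 | intermediate (not isolated)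
22 | (3S,3aS,4R,8R,8aR)-3-hydroxy-6,8a-dimethyl-8-[(3-methylbutanoyl)oxy]-3-(propan-2-yl)-1,2,3,3a,4,5,8,8a-octahydroazulen-4-yl 4-(acetyloxy)benzoate | CC1=C[C@@H](OC(=O)CC(C)C)[C@]2(C)CC[C@](O)(C(C)C)[C@@H]2[C@H](OC(=O)c2ccc(OC(C)=O)cc2)C1 | intermediate
23 | (3S,3aS,4R,8R,8aR)-3-hydroxy-6,8a-dimethyl-8-[(3-methylbutanoyl)oxy]-3-(propan-2-yl)-1,2,3,3a,4,5,8,8a-octahydroazulen-4-yl 4-hydroxybenzoate | CC1=C[C@@H](OC(=O)CC(C)C)[C@]2(C)CC[C@](O)(C(C)C)[C@@H]2[C@H](OC(=O)c2ccc(O)cc2)C1 | target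

## Step count and risks

Total step count: 12. Longest linear sequence: 11 (steps 1 and 3–12, from 1 to 23); step 2 is a one-step side branch.

The three steps most likely to fail:

**Step 11 (the proposed new three-component opening).** It may lose C10 stereochemistry through re-ionisation of the allylic ester, capture the cation at C8, or scramble the two acyl groups. The fallback uses only known reactions and runs from 19 back to 22. Me2BBr cleaves the bridging allylic ether to (3S,3aS,4R,8R,8aR)-8-bromo-6,8a-dimethyl-3-(propan-2-yl)-1,2,3,3a,4,5,8,8a-octahydroazulene-3,4-diol F1 (the bromide configuration is immaterial). N-methylmorpholine N-oxide then oxidises the allylic bromide to (3S,3aS,4R,8aR)-3,4-dihydroxy-6,8a-dimethyl-3-(propan-2-yl)-2,3,3a,4,5,8a-hexahydroazulen-8(1H)-one F2. 4-Acetoxybenzoyl chloride and pyridine esterify the only secondary hydroxyl to give (3S,3aS,4R,8aR)-3-hydroxy-6,8a-dimethyl-8-oxo-3-(propan-2-yl)-1,2,3,3a,4,5,8,8a-octahydroazulen-4-yl 4-(acetyloxy)benzoate F3. NaBH4/CeCl3 at −78 °C delivers hydride to the enone from the face opposite the angular methyl, giving (3S,3aS,4R,8R,8aR)-3,8-dihydroxy-6,8a-dimethyl-3-(propan-2-yl)-1,2,3,3a,4,5,8,8a-octahydroazulen-4-yl 4-(acetyloxy)benzoate F4. Isovaleric anhydride and DMAP acylate the allylic hydroxyl, which gives 22.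

**Step 3 (three stereochemical outcomes in one flask).** The enantioselectivity on a five-membered enynone, the facial selectivity at C5 and the syn selectivity at C6 are each unproven on this substrate. The fallback separates the events and sets out from 5. The same Cu-catalysed methyl addition is quenched with Me3SiCl and the silyl enol ether {[(3R)-3-methyl-3-{3-[(tert-butyldimethylsilyl)oxy]prop-1-yn-1-yl}cyclopent-1-en-1-yl]oxy}trimethylsilane F5 is isolated. A fluoride-triggered aldol addition with 7, using tris(dimethylamino)sulfonium difluorotrimethylsilicate in THF at −78 °C, then proceeds through a naked enolate and an open transition state, which is syn-selective whatever the enolate geometry, and returns to the route at 10.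

**Step 5 (configuration at C10 and survival of the β-hydroxy ketone).** If the gold cyclisation gives the trans-2,5 isomer or dehydrates the aldol, the diol 12 is isolated after the HF·pyridine stage. Methyl chloroformate and pyridine at −20 °C convert only the primary allylic hydroxyl into (2Z)-3-{(1S,2S)-2-[(1R)-1-hydroxy-3-methylbut-3-en-1-yl]-1-methyl-3-oxocyclopentyl}prop-2-en-1-yl methyl carbonate F6. Pd(PPh3)4 in THF then ionises the carbonate to a π-allyl complex of divalent palladium, and the C6 hydroxyl closes the ring at C10 (Tsuji–Trost etherification by zerovalent palladium), which returns to the route at 13.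

Further compounds
F1 | step 11 | (3S,3aS,4R,8R,8aR)-8-bromo-6,8a-dimethyl-3-(propan-2-yl)-1,2,3,3a,4,5,8,8a-octahydroazulene-3,4-diol | CC1=C[C@@H](Br)[C@]2(C)CC[C@](O)(C(C)C)[C@@H]2[C@H](O)C1
F2 | step 11 | (3S,3aS,4R,8aR)-3,4-dihydroxy-6,8a-dimethyl-3-(propan-2-yl)-2,3,3a,4,5,8a-hexahydroazulen-8(1H)-one | CC1=CC(=O)[C@]2(C)CC[C@](O)(C(C)C)[C@@H]2[C@H](O)C1
F3 | step 11 | (3S,3aS,4R,8aR)-3-hydroxy-6,8a-dimethyl-8-oxo-3-(propan-2-yl)-1,2,3,3a,4,5,8,8a-octahydroazulen-4-yl 4-(acetyloxy)benzoate | CC1=CC(=O)[C@]2(C)CC[C@](O)(C(C)C)[C@@H]2[C@H](OC(=O)c2ccc(OC(C)=O)cc2)C1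
F4 | step 11 | (3S,3aS,4R,8R,8aR)-3,8-dihydroxy-6,8a-dimethyl-3-(propan-2-yl)-1,2,3,3a,4,5,8,8a-octahydroazulen-4-yl 4-(acetyloxy)benzoate | CC1=C[C@@H](O)[C@]2(C)CC[C@](O)(C(C)C)[C@@H]2[C@H](OC(=O)c2ccc(OC(C)=O)cc2)C1
F5 | step 3 | {[(3R)-3-methyl-3-{3-[(tert-butyldimethylsilyl)oxy]prop-1-yn-1-yl}cyclopent-1-en-1-yl]oxy}trimethylsilane | CC(C)(C)[Si](C)(C)OCC#C[C@]1(C)CCC(O[Si](C)(C)C)=C1
F6 | step 5 | (2Z)-3-{(1S,2S)-2-[(1R)-1-hydroxy-3-methylbut-3-en-1-yl]-1-methyl-3-oxocyclopentyl}prop-2-en-1-yl methyl carbonate | COC(=O)OC/C=C\[C@]1(C)CCC(=O)[C@@H]1[C@H](O)CC(C)=C
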